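**Plan**

Retrosynthesis (flavanone numbering, double primes for the second unit): the two O1–C2 bonds of rings C are cut first (retro-oxa-Michael) to an open bis(2'-hydroxychalcone) that keeps the C3–C3'' bond; then O1–C8a and C4–C4a are cut in each ring A, leaving a bis(arylidene)succinic diacid and two arynes; the two C=C bonds of the diacid go back to anisaldehyde and dimethyl succinate.
Enabling feature: in each ring A the neighbouring carbons C8a (carrying O1) and C4a (carrying the C4 carbonyl) lie directly beside the C5 methoxy group, which is the 1-oxy-2-acyl-3-methoxy pattern a 3-methoxyaryne acquires when it inserts into the C–O bond of a carboxylic acid.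
Forward: the chain C2–C3–C3''–C2'' with both anisyl groups and both future C4 carbons is built first (double Stobbe), both rings A are attached in one operation without closing any ring, both rings C are then closed together, and the two benzyl groups are removed last.
Stereochemistry: C2 and C2'' come from a catalyst-controlled 6-endo oxa-Michael addition, C3 and C3'' from protonation and equilibration to the trans arrangement; no later step touches these centres.

Key step: step 6

Of the pseudo-enantiomeric epi-quinine- and epi-quinidine-derived thioureas, the one that gives the 2S,2''S series is used in step 7.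

**Route**

Step 1
Reactants: 1 4-methoxybenzaldehyde (2.2 equiv); 2 dimethyl succinate
Product: 5 (2E,3E)-2,3-bis(4-methoxybenzylidene)succinic acid, via mono-arylidene half-ester 3 (not isolated), via bis-arylidene half-ester 4 (not isolated)
Conditions: NaOMe (3 equiv), MeOH, reflux; then 2 M NaOH, reflux; then HCl to pH 1, recrystallise
Reagents that add atoms: sodium hydroxide, [Na+].[OH-]
Why: Two Stobbe-type condensations run in one pot: the succinate enolate adds to 1 and lactonisation followed by base-induced ring opening gives the (E)-half-ester 3, a second aldol-type condensation at its methylene group gives 4, and saponification delivers 5, each aryl group ending trans to its carboxyl group as is usual for bis(arylidene)succinic (fulgenic) acids made this way.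

Step 2
Reactants: 6 5-bromovanillin
Product: 8 2-bromo-6-methoxybenzene-1,4-diol, via aryl formate 7 (not isolated)
Conditions: 30% H2O2, 1 M NaOH, 0 °C to rt, N2; then HCl
Reagents that add atoms: hydrogen peroxide, OO
Why: Dakin oxidation: hydroperoxide adds to the aldehyde of the para-hydroxybenzaldehyde, the electron-rich aryl group migrates to oxygen and the formate 7 is hydrolysed in the basic medium, so the formyl group is replaced by the hydroxyl that will later carry the benzyl group.

Step 3
Reactants: 8 2-bromo-6-methoxybenzene-1,4-diol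
Product: 9 1-bromo-3-methoxy-2,5-bis(trimethylsilyloxy)benzene
Conditions: hexamethyldisilazane, THF, reflux; concentrate, use crude
Reagents that add atoms: hexamethyldisilazane, C[Si](C)(C)N[Si](C)(C)C
Why: Silylation of both phenols with hexamethyldisilazane, which forms only ammonia as by-product and leaves the bis(silyl ether) dry enough for direct lithiation.

Step 4
Reactants: 9 1-bromo-3-methoxy-2,5-bis(trimethylsilyloxy)benzene
Product: 12 4-hydroxy-2-methoxy-6-(trimethylsilyl)phenyl trifluoromethanesulfonate, via lithium phenolate 10 (not isolated), via silyl ether triflate 11 (not isolated)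
Conditions: n-BuLi (1.05 equiv), THF, −78 °C; Tf2O, −78 °C; then 1 M HCl, THF, rt
Reagents that add atoms: trifluoromethanesulfonic anhydride, O=S(=O)(OS(=O)(=O)C(F)(F)F)C(F)(F)F
Why: Bromine–lithium exchange followed by a retro-Brook (1,3 O-to-C) silyl shift, which only the silyloxy group ortho to lithium can undergo, so the two oxygens are told apart without any selective protection; the lithium phenolate 10 is triflated, and the remaining aryl silyl ether of 11 is hydrolysed by dilute acid while the C–Si bond, meta to both oxygen donors, resists protodesilylation.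

Step 5
Reactants: 12 4-hydroxy-2-methoxy-6-(trimethylsilyl)phenyl trifluoromethanesulfonate; 13 benzyl bromide
Product: 14 4-(benzyloxy)-2-methoxy-6-(trimethylsilyl)phenyl trifluoromethanesulfonate
Conditions: K2CO3, acetone, rt
Reagents that add atoms: none
Why: Williamson etherification of the only free phenol; the aryl triflate and the aryl silane tolerate K2CO3 at room temperature, and because the hydroxyl is meta to silicon no silyl transfer to oxygen, and hence no premature aryne release, is possible.

Step 6
Reactants: 5 (2E,3E)-2,3-bis(4-methoxybenzylidene)succinic acid; 14 4-(benzyloxy)-2-methoxy-6-(trimethylsilyl)phenyl trifluoromethanesulfonate (2.5 equiv)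
Product: 18 (2E,3E)-1,4-bis(4-benzyloxy-2-hydroxy-6-methoxyphenyl)-2,3-bis(4-methoxybenzylidene)butane-1,4-dione, via dicesium dicarboxylate 15 (not isolated), via mono-inserted dicesium salt 16 (not isolated), via dicesium bis(phenolate) 17 (not isolated)
Conditions: Cs2CO3 (1.0 equiv), MeOH, rt, evaporate and dry (toluene azeotrope, vacuum); then CsF (6 equiv), 18-crown-6, THF, 50 °C, 14 added slowly; then AcOH, −20 °C
Reagents that add atoms: none
Why: Fluoride removes the silyl group of 14 and triflate leaves, releasing 5-benzyloxy-3-methoxybenzyne; a carboxylate oxygen of 15 adds to it, the aryl anion attacks its own ester carbonyl through a four-membered transition state and the resulting alkoxide opens to the ortho-acyl phenolate, so the former acid oxygen becomes O1 and the former acid carbon C4, and the sequence repeats at the second carboxylate (16 to 17). The closest known reaction type is the fluoride-induced insertion of arynes into the C–O bond of carboxylic acids, acrylic acids included, which gives ortho-hydroxyaryl ketones. No ring of the target closes and no stereocentre arises here; four skeletal bonds form (O1–C8a and C4–C4a, twice). Regioselectivity is required and is secured by the methoxy group next to the triple bond (future C5), which distorts the aryne and stabilises charge on the adjacent carbon, so oxygen bonds to the remote carbon that carried silicon (C8a) and the acyl group ends on the carbon that carried the triflate (C4a), the meta benzyloxy group exerting only a weak opposing bias. Chemoselectivity is secured by the proton-free medium (dried dicarboxylate, crown-ether-solubilised CsF, THF): the aryl anion can only transfer the acyl group instead of being protonated to an O-aryl ester, and the phenolate cannot turn over to a flavanone because ring closure would trade a phenolate for a far more basic enolate, so the cold acetic acid quench should deliver the hydrogen-bonded open bis-chalcone. Slow addition of 14 keeps the aryne concentration low so that the carboxylates outcompete the chelated product phenolates.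

Step 7
Reactants: 18 (2E,3E)-1,4-bis(4-benzyloxy-2-hydroxy-6-methoxyphenyl)-2,3-bis(4-methoxybenzylidene)butane-1,4-dione
Product: 20 (2S,3R,2''S,3''R)-7,7''-bis(benzyloxy)-4',4''',5,5''-tetramethoxy-3,3''-biflavanone, via half-closed flavanone 19 (not isolated)
Conditions: N-[3,5-bis(trifluoromethyl)phenyl]-N'-(6'-methoxycinchonan-9-yl)thiourea (20 mol %; epi-quinine or epi-quinidine series, whichever gives 20), toluene, 0 °C to rt; chromatography
Reagents that add atoms: none
Why: Proposed new method: the quinuclidine nitrogen of the catalyst deprotonates each chelated 2'-hydroxyl while the thiourea hydrogen-bonds the neighbouring enone carbonyl, so each phenoxide adds 6-endo-trig to its own β-carbon from the catalyst-selected face (C2 and C2'' set as S), the enolates are protonated and equilibrated by the same amine to the trans (3R, 3''R) arrangement with the 2-aryl group and the C3–C3'' bond both equatorial, and the twofold character of the reaction should raise the enantiopurity of the C2-symmetric product because mismatched events end in the separable meso diastereomer; the closest known reaction type is the cinchona-thiourea-catalysed enantioselective oxa-Michael cyclisation of α-substituted 2'-hydroxychalcones (alkylidene β-keto esters) to flavanones, extended here to a non-activated, α-branched bis-chalcone.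

Step 8
Reactants: 20 (2S,3R,2''S,3''R)-7,7''-bis(benzyloxy)-4',4''',5,5''-tetramethoxy-3,3''-biflavanone
Product: 21 4',4''',5,5''-tetramethylchamaejasmin
Conditions: H2 (1 atm), 10% Pd/C, EtOAc/MeOH, rt
Reagents that add atoms: none
Why: Hydrogenolysis of the two aryl benzyl ethers over Pd/C under neutral conditions, a standard deprotection of benzyl-protected flavanones that should leave the aryl ketones, the cyclic benzylic C2–O1 bonds and the base-sensitive C3 centres untouched when it is stopped at full debenzylation.

**Compound list**

1 | 4-methoxybenzaldehyde (anisaldehyde) | COc1ccc(C=O)cc1 | starting material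
2 | dimethyl succinate | COC(=O)CCC(=O)OC | starting material
3 | (E)-3-(methoxycarbonyl)-4-(4-methoxyphenyl)but-3-enoic acid (mono-arylidene half-ester, present as its sodium salt) | COc1ccc(/C=C(/C(=O)OC)CC(=O)O)cc1 | intermediate
4 | (2E,3E)-3-(methoxycarbonyl)-2-(4-methoxybenzylidene)-4-(4-methoxyphenyl)but-3-enoic acid (bis-arylidene half-ester, present as its sodium salt) | COc1ccc(/C=C(/C(=O)OC)C(=C/c2ccc(OC)cc2)\C(=O)O)cc1 | intermediate
5 | (2E,3E)-2,3-bis(4-methoxybenzylidene)succinic acid | COc1ccc(/C=C(/C(=O)O)C(=C/c2ccc(OC)cc2)\C(=O)O)cc1 | intermediate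
6 | 5-bromovanillin (3-bromo-4-hydroxy-5-methoxybenzaldehyde) | COc1cc(C=O)cc(Br)c1O | starting material
7 | 3-bromo-4-hydroxy-5-methoxyphenyl formate | COc1cc(OC=O)cc(Br)c1O | intermediate
8 | 2-bromo-6-methoxybenzene-1,4-diol | COc1cc(O)cc(Br)c1O | intermediate
9 | 1-bromo-3-methoxy-2,5-bis(trimethylsilyloxy)benzene | COc1cc(O[Si](C)(C)C)cc(Br)c1O[Si](C)(C)C | intermediate
10 | lithium 2-methoxy-6-(trimethylsilyl)-4-(trimethylsilyloxy)phenolate | COc1cc(O[Si](C)(C)C)cc([Si](C)(C)C)c1[O-].[Li+] | intermediate
11 | 2-methoxy-6-(trimethylsilyl)-4-(trimethylsilyloxy)phenyl trifluoromethanesulfonate | COc1cc(O[Si](C)(C)C)cc([Si](C)(C)C)c1OS(=O)(=O)C(F)(F)F | intermediate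
12 | 4-hydroxy-2-methoxy-6-(trimethylsilyl)phenyl trifluoromethanesulfonate | COc1cc(O)cc([Si](C)(C)C)c1OS(=O)(=O)C(F)(F)F | intermediate
13 | benzyl bromide | BrCc1ccccc1 | starting material
14 | 4-(benzyloxy)-2-methoxy-6-(trimethylsilyl)phenyl trifluoromethanesulfonate | COc1cc(OCc2ccccc2)cc([Si](C)(C)C)c1OS(=O)(=O)C(F)(F)F | intermediate
15 | dicesium (2E,3E)-2,3-bis(4-methoxybenzylidene)succinate | COc1ccc(/C=C(/C(=O)[O-])C(=C/c2ccc(OC)cc2)\C(=O)[O-])cc1.[Cs+].[Cs+] | intermediate
16 | dicesium (2E,3E)-3-(4-benzyloxy-6-methoxy-2-oxidobenzoyl)-2-(4-methoxybenzylidene)-4-(4-methoxyphenyl)but-3-enoate | COc1ccc(/C=C(/C(=O)c2c([O-])cc(OCc3ccccc3)cc2OC)C(=C/c2ccc(OC)cc2)\C(=O)[O-])cc1.[Cs+].[Cs+] | intermediate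
17 | dicesium bis(phenolate) of 18 | COc1ccc(/C=C(/C(=O)c2c([O-])cc(OCc3ccccc3)cc2OC)C(=C/c2ccc(OC)cc2)\C(=O)c2c([O-])cc(OCc3ccccc3)cc2OC)cc1.[Cs+].[Cs+] | intermediate
18 | (2E,3E)-1,4-bis(4-benzyloxy-2-hydroxy-6-methoxyphenyl)-2,3-bis(4-methoxybenzylidene)butane-1,4-dione | COc1ccc(/C=C(/C(=O)c2c(O)cc(OCc3ccccc3)cc2OC)C(=C/c2ccc(OC)cc2)\C(=O)c2c(O)cc(OCc3ccccc3)cc2OC)cc1 | intermediate
19 | (2S,3R)-7-benzyloxy-3-[(E)-1-(4-benzyloxy-2-hydroxy-6-methoxybenzoyl)-2-(4-methoxyphenyl)vinyl]-5-methoxy-2-(4-methoxyphenyl)chroman-4-one | COc1ccc([C@H]2Oc3cc(OCc4ccccc4)cc(OC)c3C(=O)[C@@H]2C(=C/c2ccc(OC)cc2)\C(=O)c2c(O)cc(OCc3ccccc3)cc2OC)cc1 | intermediate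
20 | (2S,3R,2''S,3''R)-7,7''-bis(benzyloxy)-4',4''',5,5''-tetramethoxy-3,3''-biflavanone, i.e. (2S,2'S,3R,3'R)-7,7'-bis(benzyloxy)-5,5'-dimethoxy-2,2'-bis(4-methoxyphenyl)-[3,3'-bichromane]-4,4'-dione | COc1ccc([C@H]2Oc3cc(OCc4ccccc4)cc(OC)c3C(=O)[C@@H]2[C@H]2C(=O)c3c(OC)cc(OCc4ccccc4)cc3O[C@@H]2c2ccc(OC)cc2)cc1 | intermediate
21 | 4',4''',5,5''-tetramethylchamaejasmin, i.e. (2S,2'S,3R,3'R)-7,7'-dihydroxy-5,5'-dimethoxy-2,2'-bis(4-methoxyphenyl)-[3,3'-bichromane]-4,4'-dione | COc1ccc([C@H]2Oc3cc(O)cc(OC)c3C(=O)[C@@H]2[C@H]2C(=O)c3c(OC)cc(O)cc3O[C@@H]2c2ccc(OC)cc2)cc1 | target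

**Step count**

Total: 8 steps. Longest linear sequence: 7 steps (6 → 8 → 9 → 12 → 14 → 18 → 20 → 21); the diacid branch (1 + 2 → 5) joins at step 6.

**Steps most likely to fail**

1. Step 7. The non-activated, α-branched and twisted enones may add the catalyst-bound phenoxide slowly or with poor facial selectivity. The half-closed intermediate may lose its γ-proton and suffer alkene migration. Reversible ring opening under the amine may erode enantiopurity over time. The fallback sets out from 18 and comes back at 20. Compound 18 is isomerised under thermodynamic control with NaOAc in refluxing EtOH (the classical chalcone–flavanone isomerisation). This should give the racemic trans,trans C2-symmetric biflavanone, that is 20 together with its enantiomer (2R,3S,2''R,3''S)-7,7''-bis(benzyloxy)-4',4''',5,5''-tetramethoxy-3,3''-biflavanone F1, besides the meso (2S,3R,2''R,3''S) diastereomer F2. F2 is removed by chromatography or crystallisation, and 20 is separated from F1 by preparative HPLC on a polysaccharide-based chiral stationary phase.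

2. Step 6. The aryl anion may be protonated before the acyl shift (O-arylation instead of insertion), the phenolates may close to racemic flavanones in the flask, or the product phenolates may be arylated further by excess aryne. The fallback sets out from 5 and comes back at 18. Compound 5 is converted with MeNHOMe·HCl, EDC·HCl, HOBt and i-Pr2NEt in CH2Cl2 into the bis(N-methoxy-N-methylamide) F3. Separately, commercial 5-methoxybenzene-1,3-diol (COc1cc(O)cc(O)c1) is benzylated twice with 13 (K2CO3, DMF) to 1,3-bis(benzyloxy)-5-methoxybenzene F4. Bromination with NBS is expected to favour the two equivalent positions between a benzyloxy and the methoxy group over the more hindered one between the two benzyloxy groups, giving 1,5-bis(benzyloxy)-2-bromo-3-methoxybenzene F5, which is purified by crystallisation. Exchange with n-BuLi in THF at −78 °C gives 2,4-bis(benzyloxy)-6-methoxyphenyllithium F6, which adds to F3 to give (2E,3E)-1,4-bis[2,4-bis(benzyloxy)-6-methoxyphenyl]-2,3-bis(4-methoxybenzylidene)butane-1,4-dione F7. MgBr2·OEt2 in toluene/Et2O then cleaves, through chelation, only the benzyl ethers ortho to the carbonyl groups and returns 18.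

3. Step 1. The one-pot sequence may stall after the first condensation, or the double bond of the half-ester may migrate, leaving mixtures that are hard to purify. The fallback sets out from 1 and 2 and comes back at 5. A single Stobbe condensation (one equivalent of 1, KOt-Bu, t-BuOH) gives 3, which is isolated. Fischer esterification (MeOH, cat. H2SO4) gives dimethyl (E)-2-(4-methoxybenzylidene)succinate F8. A second Stobbe condensation of F8 with 1 (NaOMe, MeOH) gives 4, and saponification with aqueous NaOH gives 5.

**Further compounds**

F1 | step 7 | (2R,3S,2''R,3''S)-7,7''-bis(benzyloxy)-4',4''',5,5''-tetramethoxy-3,3''-biflavanone (enantiomer of 20) | COc1ccc([C@@H]2Oc3cc(OCc4ccccc4)cc(OC)c3C(=O)[C@H]2[C@@H]2C(=O)c3c(OC)cc(OCc4ccccc4)cc3O[C@H]2c2ccc(OC)cc2)cc1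
F2 | step 7 | (2S,3R,2''R,3''S)-7,7''-bis(benzyloxy)-4',4''',5,5''-tetramethoxy-3,3''-biflavanone (meso diastereomer) | COc1ccc([C@H]2Oc3cc(OCc4ccccc4)cc(OC)c3C(=O)[C@@H]2[C@@H]2C(=O)c3c(OC)cc(OCc4ccccc4)cc3O[C@H]2c2ccc(OC)cc2)cc1
F3 | step 6 | (2E,3E)-N1,N4-dimethoxy-N1,N4-dimethyl-2,3-bis(4-methoxybenzylidene)succinamide | COc1ccc(/C=C(/C(=O)N(C)OC)C(=C/c2ccc(OC)cc2)\C(=O)N(C)OC)cc1
F4 | step 6 | 1,3-bis(benzyloxy)-5-methoxybenzene | COc1cc(OCc2ccccc2)cc(OCc2ccccc2)c1
F5 | step 6 | 1,5-bis(benzyloxy)-2-bromo-3-methoxybenzene | COc1cc(OCc2ccccc2)cc(OCc2ccccc2)c1Br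
F6 | step 6 | 2,4-bis(benzyloxy)-6-methoxyphenyllithium | COc1cc(OCc2ccccc2)cc(OCc2ccccc2)c1[Li]
F7 | step 6 | (2E,3E)-1,4-bis[2,4-bis(benzyloxy)-6-methoxyphenyl]-2,3-bis(4-methoxybenzylidene)butane-1,4-dione | COc1ccc(/C=C(/C(=O)c2c(OCc3ccccc3)cc(OCc3ccccc3)cc2OC)C(=C/c2ccc(OC)cc2)\C(=O)c2c(OCc3ccccc3)cc(OCc3ccccc3)cc2OC)cc1
F8 | step 1 | dimethyl (E)-2-(4-methoxybenzylidene)succinate | COc1ccc(/C=C(/C(=O)OC)CC(=O)OC)cc1
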